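**Retrosynthetic overview**
1. Target ⇒ acetylation and Stille hydroxymethylation of a 15-iodo-2,5-dihydrofuran ⇒ 5-endo iodoetherification of a macrocyclic α-allenol (dihydrofuran ring formed last).
2. α-Allenol ⇒ C1–C2 disconnection: enantioselective intramolecular propargylboration of an acyclic enal / 2-alkynyl boronate closes the 14-membered ring and sets C2 (proposed new method).
3. Enal / boronate ⇒ acetylide homologation with ICH2Bpin, and C13–C14 disconnection to an epoxy-farnesyl bromide plus lithiated 1-(trimethylsilyl)propyne.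
4. (S,S)-Epoxide (first ring formed) ⇒ Shi epoxidation of a farnesyl 1,12-diester ⇒ SeO2 oxidation of (2E,6E)-farnesyl pivalate.

Assumption: macrocycles carry cembrane numbering (ring C1–C14, C15 on C1, C16 = ring OCH2, C17 = CH2OAc) and acyclic compounds are numbered from the oxygenated terminus (chain C1 = future C2). The facial sense of the (R)-configured phosphoric acid in step 12 (Re-face attack) is taken from intermolecular allyl- and propargylborations and is first confirmed on farnesal; the antipodal acid is used if the sense is opposite.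

**Step 1**
Reactants: 1 (2E,6E)-farnesol
Product: 2 (2E,6E)-farnesyl pivalate
Conditions: PivCl, pyridine, 4-(dimethylamino)pyridine (cat.), CH2Cl2, 0 °C → rt
Reagents that add atoms: pivaloyl chloride CC(C)(C)C(=O)Cl
Why: Standard acylation of the primary allylic alcohol; the pivalate has no α-hydrogens, resists the later basic and organolithium steps and inductively deactivates the 2,3-alkene.

**Step 2**
Reactants: 2 (2E,6E)-farnesyl pivalate
Product: 3 (2E,6E,10E)-12-hydroxy-3,7,11-trimethyldodeca-2,6,10-trien-1-yl pivalate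
Conditions: SeO2 (0.3 equiv), t-BuOOH (70% aq., 3 equiv), salicylic acid (0.1 equiv), CH2Cl2, 0 °C → rt, stopped at about 60% conversion, 2 recycled
Reagents that add atoms: tert-butyl hydroperoxide CC(C)(C)OO (stoichiometric oxygen source); selenium dioxide O=[Se]=O (catalyst that relays the oxygen atom)
Why: SeO2/t-BuOOH allylic oxidation (ene reaction then [2,3]-sigmatropic shift) attacks the most electron-rich terminal trisubstituted alkene and oxidises its E-methyl group to the E-allylic alcohol, while the 2,3-alkene is deactivated by the allylic ester.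

**Step 3**
Reactants: 3 (2E,6E,10E)-12-hydroxy-3,7,11-trimethyldodeca-2,6,10-trien-1-yl pivalate
Product: 4 (2E,6E,10E)-12-acetoxy-3,7,11-trimethyldodeca-2,6,10-trien-1-yl pivalate
Conditions: Ac2O, pyridine, 4-(dimethylamino)pyridine (cat.), CH2Cl2, 0 °C
Reagents that add atoms: acetic anhydride CC(=O)OC(C)=O
Why: Routine acetylation that differentiates the two termini (acetate versus pivalate) and makes the 10,11-alkene electron-poor for the next step.

**Step 4**
Reactants: 4 (2E,6E,10E)-12-acetoxy-3,7,11-trimethyldodeca-2,6,10-trien-1-yl pivalate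
Product: 5 (2E,6S,7S,10E)-12-acetoxy-6,7-epoxy-3,7,11-trimethyldodeca-2,10-dien-1-yl pivalate
Conditions: L-fructose-derived Shi ketone (1,2:4,5-di-O-isopropylidene-β-L-erythro-2,3-hexodiulo-2,6-pyranose, 0.3 equiv), KHSO5 (1.4 equiv, supplied as 2KHSO5·KHSO4·K2SO4), K2CO3, Bu4NHSO4 (cat.), aq. Na2B4O7 buffer, MeCN–CH2(OMe)2–H2O, 0 °C
Reagents that add atoms: potassium peroxymonosulfate [K+].[O-]S(=O)(=O)OO (oxygen atom relayed by the ketone catalyst as its dioxirane)
Why: Shi asymmetric epoxidation: the chiral dioxirane reacts through the spiro transition state with the only alkene not deactivated by an allylic ester (6,7), and the L-fructose-derived ketone gives the (6S,7S)-epoxide, the mirror image of the (R,R)-epoxides formed from E-trisubstituted alkenes with the D-fructose-derived ketone.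

**Step 5**
Reactants: 5 (2E,6S,7S,10E)-12-acetoxy-6,7-epoxy-3,7,11-trimethyldodeca-2,10-dien-1-yl pivalate
Product: 6 (2E,6S,7S,10E)-6,7-epoxy-12-hydroxy-3,7,11-trimethyldodeca-2,10-dien-1-yl pivalate
Conditions: K2CO3 (0.5 equiv), MeOH, 0 °C, 1 h
Reagents that add atoms: none
Why: Base-catalysed transesterification removes the unhindered acetate far faster than the pivalate, and the epoxide is inert to methanolic carbonate at 0 °C.

**Step 6**
Reactants: 6 (2E,6S,7S,10E)-6,7-epoxy-12-hydroxy-3,7,11-trimethyldodeca-2,10-dien-1-yl pivalate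
Product: 8 (2E,6S,7S,10E)-12-bromo-6,7-epoxy-3,7,11-trimethyldodeca-2,10-dien-1-yl pivalate, via allylic mesylate 7 (not isolated)
Conditions: MsCl, Et3N, CH2Cl2, −40 °C; then LiBr, THF, 0 °C
Reagents that add atoms: lithium bromide [Li+].[Br-]
Why: Mesylation followed by SN2 displacement with bromide (Finkelstein-type) converts the primary allylic alcohol into the bromide without allylic transposition or loss of E geometry, under conditions long used on epoxy-polyprenols.

**Step 7**
Reactants: 8 (2E,6S,7S,10E)-12-bromo-6,7-epoxy-3,7,11-trimethyldodeca-2,10-dien-1-yl pivalate; 9 1-(trimethylsilyl)propyne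
Product: 11 (2E,6S,7S,10E)-6,7-epoxy-3,7,11-trimethyl-15-(trimethylsilyl)pentadeca-2,10-dien-14-yn-1-yl pivalate, via 3-lithio-1-(trimethylsilyl)propyne 10 (not isolated)
Conditions: 9 (1.3 equiv), n-BuLi, THF, −78 → −20 °C; then 8, −78 °C, 1 h
Reagents that add atoms: none
Why: SN2 alkylation of the primary allylic bromide by lithiated 1-(trimethylsilyl)propyne (propargylation), in which the silyl group enforces propargyl rather than allenyl coupling and the hindered, non-enolisable pivalate and the epoxide survive at −78 °C.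

**Step 8**
Reactants: 11 (2E,6S,7S,10E)-6,7-epoxy-3,7,11-trimethyl-15-(trimethylsilyl)pentadeca-2,10-dien-14-yn-1-yl pivalate
Product: 12 (2E,6S,7S,10E)-6,7-epoxy-3,7,11-trimethylpentadeca-2,10-dien-14-yn-1-yl pivalate
Conditions: K2CO3 (0.2 equiv), MeOH, 0 °C → rt, 1 h
Reagents that add atoms: none
Why: Methoxide-mediated protodesilylation of the alkynylsilane is fast under conditions that leave the pivalate and the epoxide untouched.

**Step 9**
Reactants: 12 (2E,6S,7S,10E)-6,7-epoxy-3,7,11-trimethylpentadeca-2,10-dien-14-yn-1-yl pivalate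
Product: 15 (2E,6S,7S,10E)-6,7-epoxy-3,7,11-trimethyl-16-(4,4,5,5-tetramethyl-1,3,2-dioxaborolan-2-yl)hexadeca-2,10-dien-14-yn-1-yl pivalate, via lithium acetylide 13 (not isolated), via iodomethylboronate ate complex 14 (not isolated)
Conditions: n-BuLi (1.0 equiv), THF, −78 °C; then ICH2Bpin (1.1 equiv), −78 °C → rt
Reagents that add atoms: 2-(iodomethyl)-4,4,5,5-tetramethyl-1,3,2-dioxaborolane ICB1OC(C)(C)C(C)(C)O1
Why: Matteson-type homologation: kinetic deprotonation of the terminal alkyne, addition of the acetylide to boron and a 1,2-metallate shift with loss of iodide give the 2-alkynyl (propargylic) pinacol boronate, the pivalate being spared at −78 °C by the much faster acid–base reaction.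

**Step 10**
Reactants: 15 (2E,6S,7S,10E)-6,7-epoxy-3,7,11-trimethyl-16-(4,4,5,5-tetramethyl-1,3,2-dioxaborolan-2-yl)hexadeca-2,10-dien-14-yn-1-yl pivalate
Product: 16 (2E,6S,7S,10E)-6,7-epoxy-3,7,11-trimethyl-16-(4,4,5,5-tetramethyl-1,3,2-dioxaborolan-2-yl)hexadeca-2,10-dien-14-yn-1-ol
Conditions: i-Bu2AlH (2.5 equiv), CH2Cl2, −78 °C; aq. potassium sodium tartrate
Reagents that add atoms: none
Why: Reductive cleavage of the pivalate with i-Bu2AlH at −78 °C, a temperature at which the trisubstituted epoxide, the alkyne and the pinacol boronate do not react.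

**Step 11**
Reactants: 16 (2E,6S,7S,10E)-6,7-epoxy-3,7,11-trimethyl-16-(4,4,5,5-tetramethyl-1,3,2-dioxaborolan-2-yl)hexadeca-2,10-dien-14-yn-1-ol
Product: 17 (2E,6S,7S,10E)-6,7-epoxy-3,7,11-trimethyl-16-(4,4,5,5-tetramethyl-1,3,2-dioxaborolan-2-yl)hexadeca-2,10-dien-14-ynal
Conditions: MnO2 (activated, 20 equiv), CH2Cl2, rt; filtered, solvent changed to toluene, used at once
Reagents that add atoms: none
Why: MnO2 oxidises only the allylic alcohol to the E-enal under neutral heterogeneous conditions that do not touch the C–B bond or the epoxide.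

**Step 12**
Reactants: 17 (2E,6S,7S,10E)-6,7-epoxy-3,7,11-trimethyl-16-(4,4,5,5-tetramethyl-1,3,2-dioxaborolan-2-yl)hexadeca-2,10-dien-14-ynal
Product: 19 (2S,7S,8S,3E,11E)-7,8-epoxy-17-norcembra-1(15),3,11,15-tetraen-2-ol, via O-pinacolboryl ether 18 (not isolated)
Conditions: (R)-3,3′-bis(2,4,6-triisopropylphenyl)-1,1′-binaphthyl-2,2′-diyl hydrogen phosphate [(R)-TRIP, 30 mol %, 5 mM], 4 Å molecular sieves, toluene, −20 °C, 17 added by syringe pump over 24 h (final 3 mM); then aq. NaHCO3 work-up
Reagents that add atoms: none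
Why: Proposed new method: a chiral-phosphoric-acid-catalysed enantioselective intramolecular carbonyl propargylboration used as a macrocyclisation, in which the acid hydrogen-bonds to a boronate oxygen and to the formyl C–H, the γ-carbon (C1) of the 2-alkynyl boronate attacks the Re face of the enal (O > C3 > H, which gives 2S) through a closed six-membered SE2′ transition state so that only the 14-membered allenyl carbinol and not a 16-membered homopropargylic alcohol can form, and slow addition into a normal catalyst concentration keeps the catalysed ring closure ahead of dimerisation and of the uncatalysed background; the closest known reaction types are the intermolecular chiral-phosphoric-acid-catalysed allyl-, allenyl- and propargylboration of aldehydes with pinacol boronates and the Lewis-acid-promoted intramolecular SE2′ additions of allyl- and allenylstannanes to aldehydes used to close 14-membered cembranoid rings.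

**Step 13**
Reactants: 19 (2S,7S,8S,3E,11E)-7,8-epoxy-17-norcembra-1(15),3,11,15-tetraen-2-ol
Product: 20 (2S,7S,8S,3E,11E)-15-iodo-2,16:7,8-diepoxy-17-norcembra-1(15),3,11-triene
Conditions: NIS (1.2 equiv), CH2Cl2, 0 °C, dark
Reagents that add atoms: N-iodosuccinimide O=C1CCC(=O)N1I
Why: Iodoetherification of the α-allenol (5-endo halocyclisation): iodonium forms on the terminal allene π-bond, the C2 hydroxyl attacks the CH2 terminus (C16) and iodine ends up on C15 of the new 2,5-dihydrofuran, the C2 stereocentre being a spectator.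

**Step 14**
Reactants: 20 (2S,7S,8S,3E,11E)-15-iodo-2,16:7,8-diepoxy-17-norcembra-1(15),3,11-triene
Product: 21 (2S,7S,8S,3E,11E)-2,16:7,8-diepoxycembra-1(15),3,11-trien-17-ol
Conditions: Bu3SnCH2OH (2 equiv), Pd(PPh3)4 (10 mol %), dioxane, 90 °C
Reagents that add atoms: (tributylstannyl)methanol OC[Sn](CCCC)(CCCC)CCCC
Why: Stille coupling: oxidative addition of the alkenyl iodide to zerovalent palladium, transmetallation of the hydroxymethyl group from tin and reductive elimination install C17 on the tetrasubstituted alkene under neutral conditions tolerated by the epoxide.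

**Step 15**
Reactants: 21 (2S,7S,8S,3E,11E)-2,16:7,8-diepoxycembra-1(15),3,11-trien-17-ol
Product: 22 (2S,7S,8S,3E,11E)-2,16:7,8-diepoxycembra-1(15),3,11-trien-17-yl acetate
Conditions: Ac2O, pyridine, 4-(dimethylamino)pyridine (cat.), CH2Cl2, 0 °C → rt
Reagents that add atoms: acetic anhydride CC(=O)OC(C)=O
Why: Routine acetylation of the primary allylic alcohol gives the target without touching any stereocentre.

**Compound list**
1 | (2E,6E)-farnesol, (2E,6E)-3,7,11-trimethyldodeca-2,6,10-trien-1-ol | CC(C)=CCC/C(C)=C/CC/C(C)=C/CO | starting material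
2 | (2E,6E)-farnesyl pivalate | CC(C)=CCC/C(C)=C/CC/C(C)=C/COC(=O)C(C)(C)C | intermediate
3 | (2E,6E,10E)-12-hydroxy-3,7,11-trimethyldodeca-2,6,10-trien-1-yl pivalate | OC/C(C)=C/CC/C(C)=C/CC/C(C)=C/COC(=O)C(C)(C)C | intermediate
4 | (2E,6E,10E)-12-acetoxy-3,7,11-trimethyldodeca-2,6,10-trien-1-yl pivalate | CC(=O)OC/C(C)=C/CC/C(C)=C/CC/C(C)=C/COC(=O)C(C)(C)C | intermediate
5 | (2E,6S,7S,10E)-12-acetoxy-6,7-epoxy-3,7,11-trimethyldodeca-2,10-dien-1-yl pivalate | CC(=O)OC/C(C)=C/CC[C@]1(C)O[C@H]1CC/C(C)=C/COC(=O)C(C)(C)C | intermediate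
6 | (2E,6S,7S,10E)-6,7-epoxy-12-hydroxy-3,7,11-trimethyldodeca-2,10-dien-1-yl pivalate | OC/C(C)=C/CC[C@]1(C)O[C@H]1CC/C(C)=C/COC(=O)C(C)(C)C | intermediate
7 | allylic mesylate: (2E,6S,7S,10E)-6,7-epoxy-12-(methanesulfonyloxy)-3,7,11-trimethyldodeca-2,10-dien-1-yl pivalate | CS(=O)(=O)OC/C(C)=C/CC[C@]1(C)O[C@H]1CC/C(C)=C/COC(=O)C(C)(C)C | intermediate (not isolated)
8 | (2E,6S,7S,10E)-12-bromo-6,7-epoxy-3,7,11-trimethyldodeca-2,10-dien-1-yl pivalate | BrC/C(C)=C/CC[C@]1(C)O[C@H]1CC/C(C)=C/COC(=O)C(C)(C)C | intermediate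
9 | 1-(trimethylsilyl)propyne | CC#C[Si](C)(C)C | starting material
10 | 3-lithio-1-(trimethylsilyl)propyne | [Li]CC#C[Si](C)(C)C | intermediate (not isolated)
11 | (2E,6S,7S,10E)-6,7-epoxy-3,7,11-trimethyl-15-(trimethylsilyl)pentadeca-2,10-dien-14-yn-1-yl pivalate | C[Si](C)(C)C#CCC/C(C)=C/CC[C@]1(C)O[C@H]1CC/C(C)=C/COC(=O)C(C)(C)C | intermediate
12 | (2E,6S,7S,10E)-6,7-epoxy-3,7,11-trimethylpentadeca-2,10-dien-14-yn-1-yl pivalate | C#CCC/C(C)=C/CC[C@]1(C)O[C@H]1CC/C(C)=C/COC(=O)C(C)(C)C | intermediate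
13 | lithium acetylide of 12 (15-lithio derivative) | [Li]C#CCC/C(C)=C/CC[C@]1(C)O[C@H]1CC/C(C)=C/COC(=O)C(C)(C)C | intermediate (not isolated)
14 | iodomethylboronate ate complex: lithium alkynyl(iodomethyl)(pinacolato)borate from 13 and ICH2Bpin | [Li+].IC[B-]1(OC(C)(C)C(C)(C)O1)C#CCC/C(C)=C/CC[C@]2(C)O[C@H]2CC/C(C)=C/COC(=O)C(C)(C)C | intermediate (not isolated)
15 | (2E,6S,7S,10E)-6,7-epoxy-3,7,11-trimethyl-16-(4,4,5,5-tetramethyl-1,3,2-dioxaborolan-2-yl)hexadeca-2,10-dien-14-yn-1-yl pivalate | CC1(C)OB(CC#CCC/C(C)=C/CC[C@]2(C)O[C@H]2CC/C(C)=C/COC(=O)C(C)(C)C)OC1(C)C | intermediate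
16 | (2E,6S,7S,10E)-6,7-epoxy-3,7,11-trimethyl-16-(4,4,5,5-tetramethyl-1,3,2-dioxaborolan-2-yl)hexadeca-2,10-dien-14-yn-1-ol | CC1(C)OB(CC#CCC/C(C)=C/CC[C@]2(C)O[C@H]2CC/C(C)=C/CO)OC1(C)C | intermediate
17 | (2E,6S,7S,10E)-6,7-epoxy-3,7,11-trimethyl-16-(4,4,5,5-tetramethyl-1,3,2-dioxaborolan-2-yl)hexadeca-2,10-dien-14-ynal | CC1(C)OB(CC#CCC/C(C)=C/CC[C@]2(C)O[C@H]2CC/C(C)=C/C=O)OC1(C)C | intermediate
18 | O-pinacolboryl ether of 19 (14-membered ring, exocyclic C1=C15=C16H2 allene, 2-OBpin) | C=C=C1CC/C(C)=C/CC[C@]2(C)O[C@H]2CC/C(C)=C/[C@@H]1OB1OC(C)(C)C(C)(C)O1 | intermediate (not isolated)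
19 | (2S,7S,8S,3E,11E)-7,8-epoxy-17-norcembra-1(15),3,11,15-tetraen-2-ol (14-membered ring, exocyclic vinylidene at C1, 2-OH) | C=C=C1CC/C(C)=C/CC[C@]2(C)O[C@H]2CC/C(C)=C/[C@@H]1O | intermediate
20 | (2S,7S,8S,3E,11E)-15-iodo-2,16:7,8-diepoxy-17-norcembra-1(15),3,11-triene (3-iodo-2,5-dihydrofuran fused at C1–C2) | IC1=C2CC/C(C)=C/CC[C@]3(C)O[C@H]3CC/C(C)=C/[C@@H]2OC1 | intermediate
21 | (2S,7S,8S,3E,11E)-2,16:7,8-diepoxycembra-1(15),3,11-trien-17-ol | OCC1=C2CC/C(C)=C/CC[C@]3(C)O[C@H]3CC/C(C)=C/[C@@H]2OC1 | intermediate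
22 | (2S,7S,8S,3E,11E)-2,16:7,8-diepoxycembra-1(15),3,11-trien-17-yl acetate (CNP0140293.1) | CC(=O)OCC1=C2CC/C(C)=C/CC[C@]3(C)O[C@H]3CC/C(C)=C/[C@@H]2OC1 | target

**Totals**
Total step count: 15. Longest linear sequence: 15 steps from (2E,6E)-farnesol (1).

**Three steps most likely to fail**

Step 12 (the new macrocyclisation). Risks are oligomerisation, a competing uncatalysed and therefore C2-unselective ring closure, and acid sensitivity of the epoxide. The fallback uses known chemistry and sets out from 12. Deprotonation with n-BuLi and addition of paraformaldehyde gives the propargylic alcohol F1. CBr4/PPh3 in CH2Cl2 at 0 °C gives the propargylic bromide F2. i-Bu2AlH at −78 °C removes the pivalate to give the bromo allylic alcohol F3, and MnO2 gives the bromo enal F4. A Nozaki–Hiyama macrocyclisation with excess CrCl2 in THF at high dilution (2-alkynyl bromides add through their γ-carbon to give 2-substituted buta-2,3-dienyl carbinols) gives the macrocyclic allenol as a mixture of C2 epimers F5. Dess–Martin periodinane with NaHCO3 gives the cross-conjugated allenyl ketone F6. Reduction with (R)-3,3-diphenyl-1-methyltetrahydro-3H-pyrrolo[1,2-c][1,3,2]oxazaborole (CBS catalyst) and catecholborane at −78 °C, the 1,1-disubstituted allenyl arm acting as the large group, sets C2 and comes back to the route at 19.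

Step 13 (iodoetherification). The iodonium source may engage the trisubstituted alkenes, with transannular participation of the epoxide oxygen. The fallback sets out from 19 and comes back at 20. Ph3PAuNTf2 (2 mol %, monovalent gold) with NIS in CH2Cl2 at −20 °C changes the bond-forming event to π-acid activation of the allene: the hydroxyl adds to the gold-bound allene and the resulting alkenylgold is intercepted by iododeauration. The C–O bond then no longer depends on a free iodonium ion and the allenol is consumed within minutes. This fallback makes no new compound (F0).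

Step 14 (Stille hydroxymethylation). Transfer of an sp3 group from tin to a hindered tetrasubstituted alkenyl iodide may be slow. The fallback sets out from 20 and comes back at 21. Methoxycarbonylation with Pd(OAc)2/dppf, CO (1 atm), MeOH and Et3N in DMF at 60 °C gives the methyl dihydrofuran-3-carboxylate F7, which i-Bu2AlH in CH2Cl2 at −78 °C reduces to 21.

**Further compounds**
F1 | step 12 | (2E,6S,7S,10E)-6,7-epoxy-16-hydroxy-3,7,11-trimethylhexadeca-2,10-dien-14-yn-1-yl pivalate | OCC#CCC/C(C)=C/CC[C@]1(C)O[C@H]1CC/C(C)=C/COC(=O)C(C)(C)C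
F2 | step 12 | (2E,6S,7S,10E)-16-bromo-6,7-epoxy-3,7,11-trimethylhexadeca-2,10-dien-14-yn-1-yl pivalate | BrCC#CCC/C(C)=C/CC[C@]1(C)O[C@H]1CC/C(C)=C/COC(=O)C(C)(C)C
F3 | step 12 | (2E,6S,7S,10E)-16-bromo-6,7-epoxy-3,7,11-trimethylhexadeca-2,10-dien-14-yn-1-ol | BrCC#CCC/C(C)=C/CC[C@]1(C)O[C@H]1CC/C(C)=C/CO
F4 | step 12 | (2E,6S,7S,10E)-16-bromo-6,7-epoxy-3,7,11-trimethylhexadeca-2,10-dien-14-ynal | BrCC#CCC/C(C)=C/CC[C@]1(C)O[C@H]1CC/C(C)=C/C=O
F5 | step 12 | (7S,8S,3E,11E)-7,8-epoxy-17-norcembra-1(15),3,11,15-tetraen-2-ol as a mixture of C2 epimers | C=C=C1CC/C(C)=C/CC[C@]2(C)O[C@H]2CC/C(C)=C/C1O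
F6 | step 12 | (7S,8S,3E,11E)-7,8-epoxy-17-norcembra-1(15),3,11,15-tetraen-2-one | C=C=C1CC/C(C)=C/CC[C@]2(C)O[C@H]2CC/C(C)=C/C1=O
F0 | step 13 | none | none
F7 | step 14 | methyl (2S,7S,8S,3E,11E)-2,16:7,8-diepoxycembra-1(15),3,11-trien-17-oate | COC(=O)C1=C2CC/C(C)=C/CC[C@]3(C)O[C@H]3CC/C(C)=C/[C@@H]2OC1
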